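In the first hours, while solid substrate is still going into solution, the intermediate passes to target by a faster step than to isomer of the product, and the dispute is whether that head start lasts to the reading.

    intermediate ⇌ isomer of the product (K1 = 93, k1 = 6.3 × 10⁻⁵ s⁻¹)
    starting material → intermediate (k2 = 0.0015 s⁻¹)
    solid substrate ⇌ starting material, rate k3*(cs3 - [starting material]) while solid is left; crystals form when [starting material] > cs3 (cs3 = 0.058 M, k3 = 4.0 × 10⁻⁵ s⁻¹)
    intermediate ⇌ target (K4 = 3.6, k4 = 1.7 × 10⁻⁴ s⁻¹)

solid substrate 0.10 M; time 15 d

* at 15 d, what has stopped the reaction, if anything has (for what has run out or reacted, a solid counts together with what of it has only dissolved) (it is still moving / all of the solid substrate has reacted / forward and back rates have come level)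
* the target standing at 15 d, as a percentage of the solid substrate charged

- as a solid, counted per litre of solution: solid substrate
- at the start none of the solid substrate is in solution
- what has only dissolved of solid substrate counts as not reacted
- the reaction counts as stopped when no species that holds the solid substrate changes by six tenths of a point or more over the second half of the time
- run time (flask): 15 d

Two people agree on the feed: the charge divided by the dissolution coefficient times the solubility gives at least 0.499 d, which is shorter than the time of reading, and the step from starting material to intermediate is one-way. The first holds to kinetic control: the intermediate splits by its forward constants, target takes 73.0 %, and this side, noting that the relaxation half-life towards target, 0.886 h, is shorter than that towards isomer of the product, 0.126 d, expects this share to stand. The second holds to thermodynamic control: with equilibrium constants K1 for the isomer and K4 for target, target's share is K4/(1+K1+K4), or 3.69 %, a gap of 69 percentage points from the first figure.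

I side with the second, and I reckon in powers of ten. Let λ be the slower nonzero eigenvalue of the first-order rate matrix of intermediate, target and isomer, with each back constant the forward one over its K; this gives λ = 1.16 × 10⁻⁵ s⁻¹. The decade time τ = ln(10)/λ = 2.30 d is the time in which, once the faster mode has faded, target's gap from its equilibrium share falls by one power of ten. The reading lies 6.53 decade times out, so the gap should have fallen by about that many powers of ten. The feed's clock, though a lower bound, is shorter than the decade time, so I commit to this ending: all of the solid substrate has reacted.

The forecast gave 3.69 % and the ending "forward and back rates have come level", holding that “the final state is set by equilibrium”.

The flask gives 3.69 % and the ending "all of the solid substrate has reacted", with solid substrate at 0 % and starting material at 0 % at 15.0 d. The kinetic view has its region early: target in this flask still read 21.9 % at 1.50 d, less than the first side's share but more than the equilibrium share, and the answer lies 5 points off at 2.79 d, which is 1.21 decade times. The neighbour flask read at 10 d stands at 4.35 decade times, so its gap should have fallen by that many powers of ten, and it reads target 3.69 %, with isomer of the product at 95.3 % and intermediate at 1.03 %.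

The constants are invented; the run is a simulation.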